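**Retrosynthetic overview** (positions numbered as in 1H-isochromene: C1, O2, C3, C4, C4a, C5–C8, C8a, in each half)
1. The C5=CH–CH=CH–C3 link is cut by a retro-Knoevenagel into the 6,8-dione half 29 (acidic C5H2 between C6=O and the C4a=C8a–C8=O enone) and the dienal half 26, two bicycles of similar size that both come from bicycle 24 by cross-metathesis at its propenyl group.
2. In 24 the pyran ring (O2, C1, C8a, C4a, C4, C3) is a 2H-pyran with sp3 C1H2 on O2 and the C3=C4 and C4a=C8a bonds running into C8=O. It is therefore the closed valence tautomer of the 1-oxatriene O=C3–C4=C4a–C8a=C1H2, and the C1–O2 bond is made last.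
3. The oxatriene is unfolded by a retro-[3,3] shift (C4 goes back from C4a to an ester oxygen on C1) with a traceless sulfinyl group on C4; this gives allylic β-keto ester 19, made from Baylis–Hillman alcohol 12 and crotonyl Meldrum's acid 15.
4. Carbocycle 12 comes from 2-methylcyclohexane-1,3-dione: O-acylation with silylated orsellinic acid, epoxidation with 1,2-acyl shift (hindered C7–O ester), CBS desymmetrization (C6 and C7), dehydrogenation, hydroxymethylation.
5. Ring order: carbocycle (purchased) → pyran (key step) → union of the two bicycles → desilylation.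

Key step: step 11

Remark: "silylated orsellinate" means 2,4-bis(triisopropylsilyloxy)-6-methylbenzoate. The sense of induction in step 4 is assigned from the usual oxazaborolidine model (quaternary carbon as the large group); the enantiomeric catalyst would be used if the sense proved opposite.

**Step 1**
Reactants: 1 orsellinic acid
Product: 3 2,4-bis(triisopropylsilyloxy)-6-methylbenzoic acid, via silyl ester 2 (not isolated)
Conditions: TIPSOTf (3.3 equiv), 2,6-lutidine, CH2Cl2, 0 °C to rt; then AcOH/THF/H2O, rt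
Reagents that add atoms: triisopropylsilyl trifluoromethanesulfonate, CC(C)[Si](OS(=O)(=O)C(F)(F)F)(C(C)C)C(C)C
Why: the silyl triflate silylates both phenols and the acid, and the silyl ester is then hydrolysed much faster than the aryl silyl ethers (protection, selective silyl ester hydrolysis).

**Step 2**
Reactants: 3 2,4-bis(triisopropylsilyloxy)-6-methylbenzoic acid; 4 2-methylcyclohexane-1,3-dione
Product: 6 2-methyl-3-oxocyclohex-1-en-1-yl silylated orsellinate (enol ester), via acid chloride 5 (not isolated)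
Conditions: (COCl)2, cat. DMF, CH2Cl2, 0 °C; then 4, Et3N, cat. DMAP, CH2Cl2, 0 °C to rt
Reagents that add atoms: none
Why: the dione enol is O-acylated by the hindered acid chloride (enol ester formation), which puts the orsellinate acyl group next to the future C7 without attack at a tertiary centre.

**Step 3**
Reactants: 6 enol ester
Product: 8 1-methyl-2,6-dioxocyclohexyl silylated orsellinate, via acyloxy epoxide 7 (not isolated)
Conditions: dimethyldioxirane (acetone solution), CH2Cl2, 0 °C to rt; then 40 °C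
Reagents that add atoms: dimethyldioxirane, CC1(C)OO1
Why: epoxidation of the enol ester and opening of the acyloxy epoxide with 1,2-acyl migration (enol ester epoxide rearrangement) form the hindered tertiary ester intramolecularly; the product has a mirror plane through C7 and is achiral.

**Step 4**
Reactants: 8 1-methyl-2,6-dioxocyclohexyl silylated orsellinate
Product: 9 (1R,2R)-2-hydroxy-1-methyl-6-oxocyclohexyl silylated orsellinate
Conditions: (S)-2-methyl-CBS-oxazaborolidine (20 mol%), catecholborane (1.1 equiv), PhMe/CH2Cl2, −78 °C; aqueous work-up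
Reagents that add atoms: none
Why: Corey–Bakshi–Shibata reduction desymmetrizes the prochiral 2,2-disubstituted 1,3-dione: the catalyst chooses one enantiotopic carbonyl (carbinol R), and hydride enters anti to the aroyloxy group (steric and polar Felkin–Anh control), so OH ends cis to the ester and the quaternary carbon becomes R.

**Step 5**
Reactants: 9 hydroxy ketone
Product: 10 (1R,2R)-1-methyl-6-oxo-2-(triethylsilyloxy)cyclohexyl silylated orsellinate
Conditions: TESOTf, 2,6-lutidine, CH2Cl2, −78 °C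
Reagents that add atoms: triethylsilyl trifluoromethanesulfonate, CC[Si](CC)(CC)OS(=O)(=O)C(F)(F)F
Why: O-silylation protects the secondary alcohol against oxidation in step 6, acylation in step 9 and 1,2-acyl migration.

**Step 6**
Reactants: 10 silyl ether ketone
Product: 11 (1R,6R)-1-methyl-2-oxo-6-(triethylsilyloxy)cyclohex-3-en-1-yl silylated orsellinate (enone)
Conditions: IBX (2-iodoxybenzoic acid), DMSO/PhMe, 70 °C
Reagents that add atoms: none
Why: IBX dehydrogenation of the ketone through its enol; the other α-carbon is quaternary, so only one enone can form.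

**Step 7**
Reactants: 11 enone
Product: 12 (1R,6R)-3-(hydroxymethyl)-1-methyl-2-oxo-6-(triethylsilyloxy)cyclohex-3-en-1-yl silylated orsellinate
Conditions: 37% aq. CH2O, DMAP (20 mol%), THF/H2O, rt
Reagents that add atoms: formaldehyde, C=O
Why: Morita–Baylis–Hillman reaction: DMAP adds to the unsubstituted β-carbon, the enolate is hydroxymethylated at the α-carbon (the future C8a) and the catalyst leaves, so C1 enters at the only possible position.

**Step 8**
Reactants: 13 Meldrum's acid; 14 (E)-but-2-enoyl chloride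
Product: 15 5-[(2E)-1-hydroxybut-2-en-1-ylidene]-2,2-dimethyl-1,3-dioxane-4,6-dione
Conditions: pyridine (2 equiv), CH2Cl2, 0 °C to rt
Reagents that add atoms: none
Why: C-acylation of Meldrum's acid gives the enolized acyl Meldrum's acid, a stable precursor of the acylketene.

**Step 9**
Reactants: 12 Baylis–Hillman alcohol; 15 crotonyl Meldrum's acid
Product: 17 [(4R,5R)-5-methyl-6-oxo-5-(silylated orsellinoyloxy)-4-(triethylsilyloxy)cyclohex-1-en-1-yl]methyl (E)-3-oxohex-4-enoate, via acylketene 16 (not isolated)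
Conditions: PhMe, 90 °C
Reagents that add atoms: none
Why: on heating, 15 loses acetone and CO2 to give acylketene 16, which the primary allylic alcohol traps under neutral conditions (acylketene esterification) without touching the enone, the silyl ethers or the aryl ester.

**Step 10**
Reactants: 17 allylic β-keto ester
Product: 19 the 2-(phenylsulfinyl) derivative of 17 (mixture at C2 and sulfur), via sulfide 18 (not isolated)
Conditions: PhSCl, 2,6-lutidine, CH2Cl2, −78 to 0 °C; then mCPBA (1.0 equiv), −78 to −40 °C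
Reagents that add atoms: benzenesulfenyl chloride, ClSc1ccccc1; 3-chloroperbenzoic acid, O=C(OO)c1cccc(Cl)c1
Why: the β-keto ester enol is sulfenylated at its α-carbon and the sulfide is oxidized chemoselectively to the sulfoxide (α-sulfenylation, S-oxidation); the sulfinyl group has no β-hydrogen until step 11 and is the traceless source of the later C4=C4a unsaturation.

**Step 11**
Reactants: 19 allylic α-sulfinyl β-keto ester
Product: 23 (6R,7R)-7-methyl-8-oxo-3-[(E)-prop-1-enyl]-6-(triethylsilyloxy)-5,6,7,8-tetrahydro-1H-isochromen-7-yl silylated orsellinate, via rearranged keto acid 20 (not isolated), via keto sulfoxide 21 (not isolated), via oxatriene 22 (not isolated)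
Conditions: PhMe (0.01 M), 110 °C, argon
Reagents that add atoms: none
Why: Proposed new method: the ester enol of 19 (or its stabilized carbanion, by conjugate addition and β-elimination through the same six-membered array) moves C4 from the ester oxygen on C1 to ring carbon C4a in a decarboxylative Claisen (Carroll) rearrangement that leaves C8a=C1H2 as an exocyclic methylene; acid 20 loses CO2, the sulfoxide of 21 finds its only β-hydrogen on C4a and leaves as PhSOH by syn-elimination, and the (Z)-1-oxatriene 22 (O=C3–C4=C4a–C8a=C1H2) closes. The closest known reaction types are the Carroll rearrangement of allylic β-keto esters, the thermal sulfoxide elimination used to dehydrogenate β-dicarbonyl compounds and the oxa-6π closure of Knoevenagel-derived dienones to 2H-pyrans; their combination on the α-sulfinyl β-keto ester of a Baylis–Hillman alcohol is the untested part. The pyran ring closes by thermal disrotatory oxa-6π electrocyclization, the ketone oxygen O2 bonding to the methylene carbon C1, and the closed form is favoured because it is a doubly vinylogous ester (O2–C3=C4–C4a=C8a–C8=O). No new stereocentre remains: those at C4, C4a and sulfur are transient, and C6 and C7 cannot epimerize under neutral heating (C7 is quaternary, C6–H is not acidic). The step needs C–C bond formation at C4a and not at C1, and the Z geometry at C4=C4a: the ester tether enforces the first (attack at C1 would need a four-membered ring), and the second is reached because the E and Z dienones interconvert through the C5 dienol while only the Z isomer is removed by the electrocyclization.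

**Step 12**
Reactants: 23 silyl-protected bicycle
Product: 24 (6R,7R)-6-hydroxy-7-methyl-8-oxo-3-[(E)-prop-1-enyl]-5,6,7,8-tetrahydro-1H-isochromen-7-yl silylated orsellinate
Conditions: PPTS (cat.), MeOH/CH2Cl2, rt
Reagents that add atoms: none
Why: acid-catalysed methanolysis removes the triethylsilyl ether, while the aryl triisopropylsilyl ethers and the vinylogous-ester pyran are stable (selective desilylation).

**Step 13**
Reactants: 24 bicyclic alcohol; 25 (E)-but-2-enal
Product: 26 (6R,7R)-6-hydroxy-7-methyl-8-oxo-3-[(E)-3-oxoprop-1-enyl]-5,6,7,8-tetrahydro-1H-isochromen-7-yl silylated orsellinate (dienal half)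
Conditions: second-generation Hoveyda–Grubbs catalyst (5 mol%), excess 25, CH2Cl2, 40 °C
Reagents that add atoms: none
Why: olefin cross-metathesis exchanges the methyl end of the propenyl group for the formyl end of crotonaldehyde with E selectivity; the enol-ether and tetrasubstituted ring double bonds are too hindered and electron-poor to react.

**Step 14**
Reactants: 24 bicyclic alcohol; 27 (Z)-but-2-ene-1,4-diyl diacetate
Product: 28 (6R,7R)-3-[(E)-3-acetoxyprop-1-enyl]-6-hydroxy-7-methyl-8-oxo-5,6,7,8-tetrahydro-1H-isochromen-7-yl silylated orsellinate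
Conditions: second-generation Hoveyda–Grubbs catalyst (5 mol%), excess 27, CH2Cl2, 40 °C
Reagents that add atoms: none
Why: the same cross-metathesis with the symmetrical diacetate installs the (E)-3-acetoxypropenyl side chain of the dione half.

**Step 15**
Reactants: 28 acetoxypropenyl alcohol
Product: 29 (7R)-3-[(E)-3-acetoxyprop-1-enyl]-7-methyl-6,8-dioxo-5,6,7,8-tetrahydro-1H-isochromen-7-yl silylated orsellinate (dione half)
Conditions: Dess–Martin periodinane, CH2Cl2, 0 °C to rt
Reagents that add atoms: none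
Why: Dess–Martin oxidation of the only free alcohol gives the 6,8-dione, whose C5H2 lies between the C6 ketone and the vinylogous C8 ketone and is therefore acidic; C7 is quaternary and keeps its configuration.

**Step 16**
Reactants: 29 dione half; 26 dienal half
Product: 30 tetrakis(triisopropylsilyl) ether of the target
Conditions: ethylenediammonium diacetate (10 mol%), 4 Å molecular sieves, CH2Cl2, 0 °C to rt
Reagents that add atoms: none
Why: Knoevenagel condensation: the acidic C5H2 of 29 adds to the aldehyde of 26 and water is lost; 26 has no comparably acidic CH and 29 no aldehyde, so only the cross product should form, and reversible amine addition lets the new C5=CH bond settle in the isomer with the chain turned away from H4 (cis to C6=O, as in the target) while the enal double bond stays E.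

**Step 17**
Reactants: 30 silyl-protected dimer
Product: 31 CNP0239166.2
Conditions: TBAF/AcOH (1:1, 4.4 equiv), THF, 0 °C
Reagents that add atoms: none
Why: fluoride cleaves the four aryl silyl ethers, and buffering with acetic acid spares the allylic acetate, the hindered benzoates and the base-sensitive dienylidene dione (desilylation).

**Compound list**
1 | orsellinic acid (2,4-dihydroxy-6-methylbenzoic acid) | Cc1cc(O)cc(O)c1C(=O)O | starting material
2 | triisopropylsilyl 2,4-bis(triisopropylsilyloxy)-6-methylbenzoate | Cc1cc(O[Si](C(C)C)(C(C)C)C(C)C)cc(O[Si](C(C)C)(C(C)C)C(C)C)c1C(=O)O[Si](C(C)C)(C(C)C)C(C)C | intermediate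
3 | 2,4-bis(triisopropylsilyloxy)-6-methylbenzoic acid | Cc1cc(O[Si](C(C)C)(C(C)C)C(C)C)cc(O[Si](C(C)C)(C(C)C)C(C)C)c1C(=O)O | intermediate
4 | 2-methylcyclohexane-1,3-dione | CC1C(=O)CCCC1=O | starting material
5 | 2,4-bis(triisopropylsilyloxy)-6-methylbenzoyl chloride | Cc1cc(O[Si](C(C)C)(C(C)C)C(C)C)cc(O[Si](C(C)C)(C(C)C)C(C)C)c1C(Cl)=O | intermediate
6 | 2-methyl-3-oxocyclohex-1-en-1-yl 2,4-bis(triisopropylsilyloxy)-6-methylbenzoate | CC1=C(OC(=O)c3c(C)cc(O[Si](C(C)C)(C(C)C)C(C)C)cc3O[Si](C(C)C)(C(C)C)C(C)C)CCCC1=O | intermediate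
7 | 6-methyl-5-oxo-7-oxabicyclo[4.1.0]heptan-1-yl 2,4-bis(triisopropylsilyloxy)-6-methylbenzoate (racemic) | CC12OC1(OC(=O)c3c(C)cc(O[Si](C(C)C)(C(C)C)C(C)C)cc3O[Si](C(C)C)(C(C)C)C(C)C)CCCC2=O | intermediate
8 | 1-methyl-2,6-dioxocyclohexyl 2,4-bis(triisopropylsilyloxy)-6-methylbenzoate | CC1(OC(=O)c3c(C)cc(O[Si](C(C)C)(C(C)C)C(C)C)cc3O[Si](C(C)C)(C(C)C)C(C)C)C(=O)CCCC1=O | intermediate
9 | (1R,2R)-2-hydroxy-1-methyl-6-oxocyclohexyl 2,4-bis(triisopropylsilyloxy)-6-methylbenzoate | C1CC[C@@H](O)[C@@](C)(OC(=O)c3c(C)cc(O[Si](C(C)C)(C(C)C)C(C)C)cc3O[Si](C(C)C)(C(C)C)C(C)C)C1=O | intermediate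
10 | (1R,2R)-1-methyl-6-oxo-2-(triethylsilyloxy)cyclohexyl 2,4-bis(triisopropylsilyloxy)-6-methylbenzoate | C1CC[C@@H](O[Si](CC)(CC)CC)[C@@](C)(OC(=O)c3c(C)cc(O[Si](C(C)C)(C(C)C)C(C)C)cc3O[Si](C(C)C)(C(C)C)C(C)C)C1=O | intermediate
11 | (1R,6R)-1-methyl-2-oxo-6-(triethylsilyloxy)cyclohex-3-en-1-yl 2,4-bis(triisopropylsilyloxy)-6-methylbenzoate | C1=CC[C@@H](O[Si](CC)(CC)CC)[C@@](C)(OC(=O)c3c(C)cc(O[Si](C(C)C)(C(C)C)C(C)C)cc3O[Si](C(C)C)(C(C)C)C(C)C)C1=O | intermediate
12 | (1R,6R)-3-(hydroxymethyl)-1-methyl-2-oxo-6-(triethylsilyloxy)cyclohex-3-en-1-yl 2,4-bis(triisopropylsilyloxy)-6-methylbenzoate | OCC1=CC[C@@H](O[Si](CC)(CC)CC)[C@@](C)(OC(=O)c3c(C)cc(O[Si](C(C)C)(C(C)C)C(C)C)cc3O[Si](C(C)C)(C(C)C)C(C)C)C1=O | intermediate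
13 | Meldrum's acid (2,2-dimethyl-1,3-dioxane-4,6-dione) | CC1(C)OC(=O)CC(=O)O1 | starting material
14 | (E)-but-2-enoyl chloride | C/C=C/C(Cl)=O | starting material
15 | 5-[(2E)-1-hydroxybut-2-en-1-ylidene]-2,2-dimethyl-1,3-dioxane-4,6-dione | C/C=C/C(O)=C1C(=O)OC(C)(C)OC1=O | intermediate
16 | (4E)-hexa-1,4-diene-1,3-dione (crotonylketene) | C/C=C/C(=O)C=C=O | intermediate
17 | [(4R,5R)-5-methyl-6-oxo-5-{[2,4-bis(triisopropylsilyloxy)-6-methylbenzoyl]oxy}-4-(triethylsilyloxy)cyclohex-1-en-1-yl]methyl (E)-3-oxohex-4-enoate | C/C=C/C(=O)CC(=O)OCC1=CC[C@@H](O[Si](CC)(CC)CC)[C@@](C)(OC(=O)c3c(C)cc(O[Si](C(C)C)(C(C)C)C(C)C)cc3O[Si](C(C)C)(C(C)C)C(C)C)C1=O | intermediate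
18 | 2-(phenylsulfanyl) derivative of 17 (C2 epimers) | C/C=C/C(=O)C(Sc4ccccc4)C(=O)OCC1=CC[C@@H](O[Si](CC)(CC)CC)[C@@](C)(OC(=O)c3c(C)cc(O[Si](C(C)C)(C(C)C)C(C)C)cc3O[Si](C(C)C)(C(C)C)C(C)C)C1=O | intermediate
19 | 2-(phenylsulfinyl) derivative of 17 (mixture at C2 and S) | C/C=C/C(=O)C(S(=O)c4ccccc4)C(=O)OCC1=CC[C@@H](O[Si](CC)(CC)CC)[C@@](C)(OC(=O)c3c(C)cc(O[Si](C(C)C)(C(C)C)C(C)C)cc3O[Si](C(C)C)(C(C)C)C(C)C)C1=O | intermediate
20 | (E)-2-[(4R,5R)-4-methyl-2-methylidene-3-oxo-4-(silylated orsellinoyloxy)-5-(triethylsilyloxy)cyclohexyl]-3-oxo-2-(phenylsulfinyl)hex-4-enoic acid (mixture at the new centres) | C=C1C(C(S(=O)c4ccccc4)(C(=O)O)C(=O)/C=C/C)C[C@@H](O[Si](CC)(CC)CC)[C@@](C)(OC(=O)c3c(C)cc(O[Si](C(C)C)(C(C)C)C(C)C)cc3O[Si](C(C)C)(C(C)C)C(C)C)C1=O | intermediate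
21 | (1R,6R)-1-methyl-3-methylidene-2-oxo-4-[(E)-2-oxo-1-(phenylsulfinyl)pent-3-enyl]-6-(triethylsilyloxy)cyclohexyl silylated orsellinate (mixture at the new centres) | C=C1C(C(S(=O)c4ccccc4)C(=O)/C=C/C)C[C@@H](O[Si](CC)(CC)CC)[C@@](C)(OC(=O)c3c(C)cc(O[Si](C(C)C)(C(C)C)C(C)C)cc3O[Si](C(C)C)(C(C)C)C(C)C)C1=O | intermediate
22 | (1R,6R,4Z)-1-methyl-3-methylidene-2-oxo-4-[(E)-2-oxopent-3-enylidene]-6-(triethylsilyloxy)cyclohexyl silylated orsellinate (1-oxatriene) | C=C1/C(=C\C(=O)/C=C/C)C[C@@H](O[Si](CC)(CC)CC)[C@@](C)(OC(=O)c3c(C)cc(O[Si](C(C)C)(C(C)C)C(C)C)cc3O[Si](C(C)C)(C(C)C)C(C)C)C1=O | intermediate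
23 | (6R,7R)-7-methyl-8-oxo-3-[(E)-prop-1-enyl]-6-(triethylsilyloxy)-5,6,7,8-tetrahydro-1H-isochromen-7-yl 2,4-bis(triisopropylsilyloxy)-6-methylbenzoate | C/C=C/C1=CC2=C(CO1)C(=O)[C@](C)(OC(=O)c3c(C)cc(O[Si](C(C)C)(C(C)C)C(C)C)cc3O[Si](C(C)C)(C(C)C)C(C)C)[C@H](O[Si](CC)(CC)CC)C2 | intermediate
24 | (6R,7R)-6-hydroxy-7-methyl-8-oxo-3-[(E)-prop-1-enyl]-5,6,7,8-tetrahydro-1H-isochromen-7-yl 2,4-bis(triisopropylsilyloxy)-6-methylbenzoate | C/C=C/C1=CC2=C(CO1)C(=O)[C@](C)(OC(=O)c3c(C)cc(O[Si](C(C)C)(C(C)C)C(C)C)cc3O[Si](C(C)C)(C(C)C)C(C)C)[C@H](O)C2 | intermediate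
25 | (E)-but-2-enal (crotonaldehyde) | C/C=C/C=O | starting material
26 | (6R,7R)-6-hydroxy-7-methyl-8-oxo-3-[(E)-3-oxoprop-1-enyl]-5,6,7,8-tetrahydro-1H-isochromen-7-yl 2,4-bis(triisopropylsilyloxy)-6-methylbenzoate | O=C/C=C/C1=CC2=C(CO1)C(=O)[C@](C)(OC(=O)c3c(C)cc(O[Si](C(C)C)(C(C)C)C(C)C)cc3O[Si](C(C)C)(C(C)C)C(C)C)[C@H](O)C2 | intermediate
27 | (Z)-but-2-ene-1,4-diyl diacetate | CC(=O)OC/C=C\COC(C)=O | starting material
28 | (6R,7R)-3-[(E)-3-acetoxyprop-1-enyl]-6-hydroxy-7-methyl-8-oxo-5,6,7,8-tetrahydro-1H-isochromen-7-yl 2,4-bis(triisopropylsilyloxy)-6-methylbenzoate | CC(=O)OC/C=C/C1=CC2=C(CO1)C(=O)[C@](C)(OC(=O)c3c(C)cc(O[Si](C(C)C)(C(C)C)C(C)C)cc3O[Si](C(C)C)(C(C)C)C(C)C)[C@H](O)C2 | intermediate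
29 | (7R)-3-[(E)-3-acetoxyprop-1-enyl]-7-methyl-6,8-dioxo-5,6,7,8-tetrahydro-1H-isochromen-7-yl 2,4-bis(triisopropylsilyloxy)-6-methylbenzoate | CC(=O)OC/C=C/C1=CC2=C(CO1)C(=O)[C@](C)(OC(=O)c3c(C)cc(O[Si](C(C)C)(C(C)C)C(C)C)cc3O[Si](C(C)C)(C(C)C)C(C)C)C(=O)C2 | intermediate
30 | tetrakis(triisopropylsilyl) ether of 31 (all four phenols silylated) | CC(=O)OC/C=C/C1=CC2=C(CO1)C(=O)[C@](C)(OC(=O)c3c(C)cc(O[Si](C(C)C)(C(C)C)C(C)C)cc3O[Si](C(C)C)(C(C)C)C(C)C)C(=O)/C2=C\C=C\C1=CC2=C(CO1)C(=O)[C@](C)(OC(=O)c3c(C)cc(O[Si](C(C)C)(C(C)C)C(C)C)cc3O[Si](C(C)C)(C(C)C)C(C)C)[C@H](O)C2 | intermediate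
31 | CNP0239166.2 (dione half 7R; carbinol half 6R,7R) | CC(=O)OC/C=C/C1=CC2=C(CO1)C(=O)[C@](C)(OC(=O)c1c(C)cc(O)cc1O)C(=O)/C2=C\C=C\C1=CC2=C(CO1)C(=O)[C@](C)(OC(=O)c1c(C)cc(O)cc1O)[C@H](O)C2 | target

**Step count and risks**
Total steps: 17. Longest linear sequence: 15 steps (1–7, 9–12, 14–17).

Step 11. What may go wrong: the sulfinyl keto ester may fragment before the [3,3] shift, sulfenic acid may be lost before decarboxylation so that a carboxyl group stays on C4, or the liberated sulfenic acid may add to the methylene ketone. The fallback sets out from 12 and uses only known reaction types. Acetylation of 12 (Ac2O, pyridine) gives the Baylis–Hillman acetate F1. (E)-1-(Phenylsulfinyl)pent-3-en-2-one F2, prepared from lithiated methyl phenyl sulfoxide and (E)-N-methoxy-N-methylbut-2-enamide, is alkylated by F1 with Cs2CO3 in MeCN by conjugate addition at the ring β-carbon and loss of acetate, the usual course of such acetates with stabilized carbanions. This gives 21 as an isolated compound, and the route is rejoined at 21: heating it in toluene brings about the sulfoxide elimination and electrocyclization to 23.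

Step 16. What may go wrong: a second molecule of 29 may add in conjugate fashion to the dienylidene dione, dehydration may stall at the aldol stage, or the new double bond may scramble its geometry under amine catalysis. The fallback sets out from 23 and 29 and separates addition from dehydration. Cross-metathesis of 23 with 25 gives the silyl-protected dienal F3. Directed aldol addition of 29 to F3 under soft enolization (MgBr2·OEt2, i-Pr2NEt, −20 °C) gives the β-hydroxy ketone F4, which is dehydrated with catalytic DBU (E1cB) to the pentasilyl dimer F5. TBAF/AcOH then removes all five silyl groups, and the route is rejoined at 31.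

Step 3. What may go wrong: epoxidation of the electron-poor, tetrasubstituted enol ester may be too slow, or the acyloxy epoxide may hydrolyse instead of undergoing the acyl shift. The fallback sets out from 4 and 3 and forms the C7–O bond intermolecularly by a Wessely-type acyloxylation: Pb(OAc)4 is equilibrated with excess 3 (acetic acid removed under vacuum) and the lead carboxylate acyloxylates 4 at C2 in benzene. The route is rejoined at 8, and step 2 is then not needed.

**Further compounds**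
F1 | step 11 | [(4R,5R)-5-methyl-6-oxo-5-{[2,4-bis(triisopropylsilyloxy)-6-methylbenzoyl]oxy}-4-(triethylsilyloxy)cyclohex-1-en-1-yl]methyl acetate | CC(=O)OCC1=CC[C@@H](O[Si](CC)(CC)CC)[C@@](C)(OC(=O)c3c(C)cc(O[Si](C(C)C)(C(C)C)C(C)C)cc3O[Si](C(C)C)(C(C)C)C(C)C)C1=O
F2 | step 11 | (E)-1-(phenylsulfinyl)pent-3-en-2-one | C/C=C/C(=O)CS(=O)c1ccccc1
F3 | step 16 | (6R,7R)-7-methyl-8-oxo-3-[(E)-3-oxoprop-1-enyl]-6-(triethylsilyloxy)-5,6,7,8-tetrahydro-1H-isochromen-7-yl 2,4-bis(triisopropylsilyloxy)-6-methylbenzoate | O=C/C=C/C1=CC2=C(CO1)C(=O)[C@](C)(OC(=O)c3c(C)cc(O[Si](C(C)C)(C(C)C)C(C)C)cc3O[Si](C(C)C)(C(C)C)C(C)C)[C@H](O[Si](CC)(CC)CC)C2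
F4 | step 16 | aldol adduct of 29 (at C5) and F3 (β-hydroxy ketone, mixture at the two new centres) | CC(=O)OC/C=C/C1=CC2=C(CO1)C(=O)[C@](C)(OC(=O)c3c(C)cc(O[Si](C(C)C)(C(C)C)C(C)C)cc3O[Si](C(C)C)(C(C)C)C(C)C)C(=O)C2C(O)/C=C/C1=CC2=C(CO1)C(=O)[C@](C)(OC(=O)c3c(C)cc(O[Si](C(C)C)(C(C)C)C(C)C)cc3O[Si](C(C)C)(C(C)C)C(C)C)[C@H](O[Si](CC)(CC)CC)C2
F5 | step 16 | 6-O-triethylsilyl derivative of 30 (pentasilyl dimer) | CC(=O)OC/C=C/C1=CC2=C(CO1)C(=O)[C@](C)(OC(=O)c3c(C)cc(O[Si](C(C)C)(C(C)C)C(C)C)cc3O[Si](C(C)C)(C(C)C)C(C)C)C(=O)/C2=C\C=C\C1=CC2=C(CO1)C(=O)[C@](C)(OC(=O)c3c(C)cc(O[Si](C(C)C)(C(C)C)C(C)C)cc3O[Si](C(C)C)(C(C)C)C(C)C)[C@H](O[Si](CC)(CC)CC)C2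
F0 | step 3 | none | none
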